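**Plan**

- Retrosynthesis: the three phenolic benzyl ethers come off last, and the CH2 linking ring D to ring B is traced back to a diaryl ketone. Ring B (C1 OH, C2 ring-D benzyl, C3 arylethyl chain to ring A, C4 ring-C benzyl, C5 and C6 CH) is then cut at C1–C2 and C3–C4.
- Feature that allows the cut: C1, C6, C5 and C4 of ring B read as a 1,1-dioxygenated 5-arylpenta-1,3-diene (a silyl ketene acetal). C3 and C2 read as an alkyne whose C2 substituent is at the aroyl oxidation level (an ynone).
- Forward: rings A, C and D are bought as arenes, and both side chains start as 3-arylpropanals made by Heck arylation of allyl alcohol. One aldehyde becomes the ynone (alkyne homologation, acyl Sonogashira); the other becomes the diene (Doebner condensation, benzyl ester, silyl dienolate).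
- Ring B is the only ring formed, by Diels–Alder benzannulation; ketone deoxygenation and hydrogenolysis finish the route.
- Stereochemistry: the target has no stereocentre. The only geometry that matters is the E 3,4-alkene of the diene, set in the Doebner step and consumed in the annulation.

Key step: step 9

Assumption: 3-bromo-5-methoxyphenol, 1-(benzyloxy)-4-iodobenzene and 4-(benzyloxy)benzoyl chloride are taken as catalogue compounds; the geometry at the acetal C=C of the ketene acetal is without consequence because that carbon becomes aromatic.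

Step 1
Reactants: 1 3-bromo-5-methoxyphenol
Product: 2 1-(benzyloxy)-3-bromo-5-methoxybenzene
Conditions: BnBr, K2CO3, DMF, rt
Reagents that add atoms: benzyl bromide, BrCc1ccccc1
Why: Williamson ether synthesis, in which the phenoxide formed with K2CO3 displaces bromide from the benzylic halide in an SN2 reaction while the aryl bromide is inert.

Step 2
Reactants: 2 1-(benzyloxy)-3-bromo-5-methoxybenzene; 3 prop-2-en-1-ol (allyl alcohol)
Product: 4 3-[3-(benzyloxy)-5-methoxyphenyl]propanal
Conditions: Pd(OAc)2 (cat.), Bu4NCl, NaHCO3, DMF, 90 °C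
Reagents that add atoms: none
Why: Heck arylation of an allylic alcohol under phase-transfer conditions, in which the arylpalladium species adds to the terminal alkene carbon and β-hydride elimination toward the carbinol carbon gives an enol that tautomerises, so the 3-arylpropanal should form directly.

Step 3
Reactants: 4 3-[3-(benzyloxy)-5-methoxyphenyl]propanal
Product: 5 1-(benzyloxy)-3-(but-3-yn-1-yl)-5-methoxybenzene
Conditions: dimethyl (1-diazo-2-oxopropyl)phosphonate, K2CO3, MeOH, 0 °C to rt
Reagents that add atoms: dimethyl (1-diazo-2-oxopropyl)phosphonate, CC(=O)C(=[N+]=[N-])P(=O)(OC)OC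
Why: Seyferth–Gilbert homologation in the Ohira–Bestmann variant, in which methanolysis of the reagent gives the diazomethylphosphonate anion that olefinates the aldehyde, and the diazoalkene loses N2 with a 1,2-hydrogen shift to the terminal alkyne under base mild enough for an enolisable aldehyde.

Step 4
Reactants: 5 1-(benzyloxy)-3-(but-3-yn-1-yl)-5-methoxybenzene; 6 4-(benzyloxy)benzoyl chloride
Product: 7 5-[3-(benzyloxy)-5-methoxyphenyl]-1-[4-(benzyloxy)phenyl]pent-2-yn-1-one
Conditions: PdCl2(PPh3)2 (cat.), CuI (cat.), Et3N, THF, rt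
Reagents that add atoms: none
Why: Acyl Sonogashira coupling, in which the aroyl chloride adds oxidatively to zerovalent palladium, the copper acetylide of 5 transmetalates and reductive elimination gives the ynone at room temperature, where the benzyl ethers are untouched.

Step 5
Reactants: 8 1-(benzyloxy)-4-iodobenzene; 3 prop-2-en-1-ol (allyl alcohol)
Product: 9 3-[4-(benzyloxy)phenyl]propanal
Conditions: Pd(OAc)2 (cat.), Bu4NCl, NaHCO3, DMF, 40 °C
Reagents that add atoms: none
Why: The same Heck arylation of allyl alcohol, easier here because the aryl iodide undergoes oxidative addition at 40 °C, should give the linear aldehyde by insertion at the terminal carbon, β-hydride elimination toward the carbinol carbon and tautomerisation.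

Step 6
Reactants: 9 3-[4-(benzyloxy)phenyl]propanal; 10 malonic acid
Product: 12 (3E)-5-[4-(benzyloxy)phenyl]pent-3-enoic acid, via alkylidenemalonic acid 11 (not isolated)
Conditions: N-methylmorpholine, neat, 95 °C; aq. HCl work-up
Reagents that add atoms: none
Why: Knoevenagel–Doebner condensation in its tertiary-amine (deconjugative) form, in which alkylidenemalonic acid 11 decarboxylates as its amine salt with protonation at the α-carbon, a course known to give (E)-alk-3-enoic acids from unbranched aliphatic aldehydes, so the E 3,4-alkene needed for the diene should be set here.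

Step 7
Reactants: 12 (3E)-5-[4-(benzyloxy)phenyl]pent-3-enoic acid
Product: 13 benzyl (3E)-5-[4-(benzyloxy)phenyl]pent-3-enoate
Conditions: BnBr, KHCO3, DMF, rt
Reagents that add atoms: benzyl bromide, BrCc1ccccc1
Why: Carboxylate O-alkylation (SN2 esterification) with benzyl bromide under bicarbonate, a base too weak to move the β,γ-alkene into conjugation, and the benzyl ester is chosen because its alkoxy group is the one lost in the later aromatisation.

Step 8
Reactants: 13 benzyl (3E)-5-[4-(benzyloxy)phenyl]pent-3-enoate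
Product: 15 trimethyl({(1Z,3E)-1-(benzyloxy)-5-[4-(benzyloxy)phenyl]penta-1,3-dien-1-yl}oxy)silane, via lithium dienolate 14 (not isolated)
Conditions: LiN(iPr)2, THF–DMPU, −78 °C; then Me3SiCl, −78 °C to rt; pentane, filtration and concentration under argon, used crude
Reagents that add atoms: chlorotrimethylsilane, C[Si](C)(C)Cl
Why: Silyl ketene acetal formation from an ester enolate, in which LiN(iPr)2 removes the doubly activated α-proton of the β,γ-unsaturated ester to give dienolate 14 with the E alkene intact and Me3SiCl silylates it on oxygen to the 1-alkoxy-1-silyloxy diene (1Z expected with DMPU, though this geometry is of no consequence).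

Step 9
Reactants: 15 trimethyl({(1Z,3E)-1-(benzyloxy)-5-[4-(benzyloxy)phenyl]penta-1,3-dien-1-yl}oxy)silane; 7 5-[3-(benzyloxy)-5-methoxyphenyl]-1-[4-(benzyloxy)phenyl]pent-2-yn-1-one
Product: 17 [4-(benzyloxy)phenyl]{3-[4-(benzyloxy)benzyl]-2-{2-[3-(benzyloxy)-5-methoxyphenyl]ethyl}-6-hydroxyphenyl}methanone, via cyclohexa-1,4-diene cycloadduct 16 (not isolated)
Conditions: 15 (2 equiv), PhMe, 100 °C, sealed tube; then 1 M HCl, THF, rt
Reagents that add atoms: none
Why: The ketene acetal 15 is a strongly polarised, electron-rich diene that should add to the alkyne of 7 in a concerted but asynchronous normal-demand Diels–Alder reaction, the bond from its CH2Ar-bearing terminus to the chain-bearing β-carbon of the ynone running ahead of the bond from the acetal carbon to the aroyl-bearing α-carbon. The closest known reaction type is the benzannulation of 1-alkoxy-1-silyloxy-1,3-dienes with acetylenic ketones and esters to ortho-acyl phenols and salicylates. Ring B closes as a six-membered carbocycle by intermolecular (4+2) cycloaddition that forms both ring bonds (C3–C4 and C1–C2 of ring B) in one step and gives cyclohexa-1,4-diene 16; dilute acid then cleaves the O–Si bond, the hemiketal expels benzyl alcohol and the cross-conjugated dienone tautomerises to phenol 17. No stereocentre survives, since the two sp3 ring carbons of 16 (a mixture of diastereomers) both become aromatic. The step needs regioselectivity, namely the acetal carbon bonded to the aroyl-bearing carbon, and this is secured by the two oxygen donors at C1 of the diene, which put the largest HOMO coefficient on the remote terminus so that it pairs with the β-carbon of the ynone, where the LUMO coefficient is largest; the E 3,4-alkene keeps the CH2Ar group outside and lets the diene reach its s-cis form. Because the alkoxy group is benzyl, a stray loss of silanol in place of benzyl alcohol would only leave a benzyl ether of the kind that hydrogenolysis removes.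

Step 10
Reactants: 17 [4-(benzyloxy)phenyl]{3-[4-(benzyloxy)benzyl]-2-{2-[3-(benzyloxy)-5-methoxyphenyl]ethyl}-6-hydroxyphenyl}methanone
Product: 20 2,4-bis[4-(benzyloxy)benzyl]-3-{2-[3-(benzyloxy)-5-methoxyphenyl]ethyl}phenol, via aryl ethyl carbonate 18 (not isolated), via ortho-quinone methide 19 (not isolated)
Conditions: ClCO2Et, Et3N, THF, 0 °C; then NaBH4, THF–H2O, 0 °C to rt
Reagents that add atoms: none
Why: Reductive deoxygenation of an ortho-acyl phenol through its carbonate, in which NaBH4 reduces the ketone of 18, the alkoxide takes over the ethoxycarbonyl group and is expelled by the phenoxide to give ortho-quinone methide 19, and a second hydride adds to its exocyclic carbon to give the benzylic CH2, a base-mediated path chosen because it avoids a benzhydryl cation that could close a seven-membered ring onto ring A by Friedel–Crafts alkylation.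

Step 11
Reactants: 20 2,4-bis[4-(benzyloxy)benzyl]-3-{2-[3-(benzyloxy)-5-methoxyphenyl]ethyl}phenol
Product: 21 2,4-bis(4-hydroxybenzyl)-3-[2-(3-hydroxy-5-methoxyphenyl)ethyl]phenol
Conditions: H2 (1 atm), 10% Pd/C, EtOAc–MeOH, rt
Reagents that add atoms: none
Why: Catalytic hydrogenolysis should cleave the three benzyl aryl ethers as toluene, while the diarylmethane CH2 groups, the bibenzyl chain and the methyl ether are stable to H2 over Pd/C at room temperature.

**Compound list**

1 | 3-bromo-5-methoxyphenol | COc1cc(O)cc(Br)c1 | starting material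
2 | 1-(benzyloxy)-3-bromo-5-methoxybenzene | COc1cc(Br)cc(OCc2ccccc2)c1 | intermediate
3 | prop-2-en-1-ol (allyl alcohol) | C=CCO | starting material
4 | 3-[3-(benzyloxy)-5-methoxyphenyl]propanal | O=CCCc1cc(OC)cc(OCc2ccccc2)c1 | intermediate
5 | 1-(benzyloxy)-3-(but-3-yn-1-yl)-5-methoxybenzene | C#CCCc1cc(OC)cc(OCc2ccccc2)c1 | intermediate
6 | 4-(benzyloxy)benzoyl chloride | O=C(Cl)c1ccc(OCc2ccccc2)cc1 | starting material
7 | 5-[3-(benzyloxy)-5-methoxyphenyl]-1-[4-(benzyloxy)phenyl]pent-2-yn-1-one | O=C(C#CCCc1cc(OC)cc(OCc2ccccc2)c1)c1ccc(OCc2ccccc2)cc1 | intermediate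
8 | 1-(benzyloxy)-4-iodobenzene | Ic1ccc(OCc2ccccc2)cc1 | starting material
9 | 3-[4-(benzyloxy)phenyl]propanal | O=CCCc1ccc(OCc2ccccc2)cc1 | intermediate
10 | malonic acid | OC(=O)CC(=O)O | starting material
11 | 2-{3-[4-(benzyloxy)phenyl]propylidene}propanedioic acid | OC(=O)C(=CCCc1ccc(OCc2ccccc2)cc1)C(=O)O | intermediate
12 | (3E)-5-[4-(benzyloxy)phenyl]pent-3-enoic acid | OC(=O)C/C=C/Cc1ccc(OCc2ccccc2)cc1 | intermediate
13 | benzyl (3E)-5-[4-(benzyloxy)phenyl]pent-3-enoate | O=C(C/C=C/Cc1ccc(OCc2ccccc2)cc1)OCc1ccccc1 | intermediate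
14 | lithium (1E,3E)-1-(benzyloxy)-5-[4-(benzyloxy)phenyl]penta-1,3-dien-1-olate | [Li+].[O-]/C(OCc1ccccc1)=C\C=C\Cc1ccc(OCc2ccccc2)cc1 | intermediate
15 | trimethyl({(1Z,3E)-1-(benzyloxy)-5-[4-(benzyloxy)phenyl]penta-1,3-dien-1-yl}oxy)silane | C[Si](C)(C)O/C(OCc1ccccc1)=C\C=C\Cc1ccc(OCc2ccccc2)cc1 | intermediate
16 | {6-(benzyloxy)-3-[4-(benzyloxy)benzyl]-2-{2-[3-(benzyloxy)-5-methoxyphenyl]ethyl}-6-[(trimethylsilyl)oxy]cyclohexa-1,4-dien-1-yl}[4-(benzyloxy)phenyl]methanone (mixture of diastereomers) | C[Si](C)(C)OC1(OCc2ccccc2)C=CC(Cc2ccc(OCc3ccccc3)cc2)C(CCc2cc(OC)cc(OCc3ccccc3)c2)=C1C(=O)c1ccc(OCc2ccccc2)cc1 | intermediate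
17 | [4-(benzyloxy)phenyl]{3-[4-(benzyloxy)benzyl]-2-{2-[3-(benzyloxy)-5-methoxyphenyl]ethyl}-6-hydroxyphenyl}methanone | Oc1ccc(Cc2ccc(OCc3ccccc3)cc2)c(CCc2cc(OC)cc(OCc3ccccc3)c2)c1C(=O)c1ccc(OCc2ccccc2)cc1 | intermediate
18 | 2-[4-(benzyloxy)benzoyl]-4-[4-(benzyloxy)benzyl]-3-{2-[3-(benzyloxy)-5-methoxyphenyl]ethyl}phenyl ethyl carbonate | CCOC(=O)Oc1ccc(Cc2ccc(OCc3ccccc3)cc2)c(CCc2cc(OC)cc(OCc3ccccc3)c2)c1C(=O)c1ccc(OCc2ccccc2)cc1 | intermediate
19 | 6-[4-(benzyloxy)benzylidene]-4-[4-(benzyloxy)benzyl]-5-{2-[3-(benzyloxy)-5-methoxyphenyl]ethyl}cyclohexa-2,4-dien-1-one (alkene geometry not defined) | O=C1C=CC(Cc2ccc(OCc3ccccc3)cc2)=C(CCc2cc(OC)cc(OCc3ccccc3)c2)C1=Cc1ccc(OCc2ccccc2)cc1 | intermediate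
20 | 2,4-bis[4-(benzyloxy)benzyl]-3-{2-[3-(benzyloxy)-5-methoxyphenyl]ethyl}phenol | Oc1ccc(Cc2ccc(OCc3ccccc3)cc2)c(CCc2cc(OC)cc(OCc3ccccc3)c2)c1Cc1ccc(OCc2ccccc2)cc1 | intermediate
21 | 2,4-bis(4-hydroxybenzyl)-3-[2-(3-hydroxy-5-methoxyphenyl)ethyl]phenol | COc1cc(O)cc(CCc2c(Cc3ccc(O)cc3)ccc(O)c2Cc2ccc(O)cc2)c1 | target

**Step count and risks**

Total steps: 11. Longest linear sequence: 7 steps (steps 1, 2, 3, 4, 9, 10, 11, or equally steps 5, 6, 7, 8, 9, 10, 11).

Steps most likely to fail:

Step 9. The cycloaddition may be outrun by protodesilylation or thermal decay of the ketene acetal, because the β-carbon of the ynone is substituted and the para-alkoxyaryl ketone is only a moderate activator. A conjugate addition that does not close the ring is the other way it can go wrong. The fallback keeps the same two ring bonds but uses a stronger activating group and sets out from 5. Deprotonation with nBuLi in THF at −78 °C gives lithium acetylide F1, which is formylated with DMF (reverse quench into aqueous KH2PO4) to 5-[3-(benzyloxy)-5-methoxyphenyl]pent-2-ynal F2. This ynal should react with 15 at or below room temperature to give cycloadduct F3, and the same acid work-up should give salicylaldehyde F4. Addition of commercial 4-(benzyloxy)phenylmagnesium bromide (excess, THF, 0 °C) gives diol F5. MnO2 in CH2Cl2 then oxidises its benzhydrylic alcohol, which brings the route back at 17.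

Step 8. Claisen self-condensation of the ester enolate, silylation on carbon, or hydrolysis of the trimethylsilyl ketene acetal during solvent exchange may erode the diene before it is used. The fallback sets out from acid 12 and bypasses 13 and 15. Two equivalents of LiN(iPr)2 in THF give dilithium dienediolate F6, which cannot self-condense, and Me3SiCl converts it into bis(trimethylsilyl) ketene acetal F7. Heating F7 with 7 in toluene should give cycloadduct F8, whose bis(silyl) ketal is hydrolysed by dilute acid to the dienone and tautomerises, so the route is rejoined at 17.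

Step 10. Hydride may attack the carbonate carbonyl faster than the doubly ortho-substituted ketone, which only returns 17, or the relay may stall at the benzhydrol stage. The fallback sets out from 17 and replaces the quinone methide relay by carbinol hydrogenolysis. BnBr and K2CO3 in DMF cap the phenol as tetrabenzyl ketone F9, so that no phenoxide deactivates the carbonyl. LiAlH4 in THF reduces it to carbinol F10. H2 over Pd/C in EtOAc–AcOH then removes the four benzyl groups and the benzhydrylic hydroxyl in one operation, returning to the route at 21.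

**Further compounds**

F1 | step 9 | lithium 4-[3-(benzyloxy)-5-methoxyphenyl]but-1-yn-1-ide | [Li+].[C-]#CCCc1cc(OC)cc(OCc2ccccc2)c1
F2 | step 9 | 5-[3-(benzyloxy)-5-methoxyphenyl]pent-2-ynal | O=CC#CCCc1cc(OC)cc(OCc2ccccc2)c1
F3 | step 9 | 6-(benzyloxy)-3-[4-(benzyloxy)benzyl]-2-{2-[3-(benzyloxy)-5-methoxyphenyl]ethyl}-6-[(trimethylsilyl)oxy]cyclohexa-1,4-diene-1-carbaldehyde | C[Si](C)(C)OC1(OCc2ccccc2)C=CC(Cc2ccc(OCc3ccccc3)cc2)C(CCc2cc(OC)cc(OCc3ccccc3)c2)=C1C=O
F4 | step 9 | 3-[4-(benzyloxy)benzyl]-2-{2-[3-(benzyloxy)-5-methoxyphenyl]ethyl}-6-hydroxybenzaldehyde | O=Cc1c(O)ccc(Cc2ccc(OCc3ccccc3)cc2)c1CCc1cc(OC)cc(OCc2ccccc2)c1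
F5 | step 9 | 4-[4-(benzyloxy)benzyl]-2-{[4-(benzyloxy)phenyl](hydroxy)methyl}-3-{2-[3-(benzyloxy)-5-methoxyphenyl]ethyl}phenol (racemic) | OC(c1ccc(OCc2ccccc2)cc1)c1c(O)ccc(Cc2ccc(OCc3ccccc3)cc2)c1CCc1cc(OC)cc(OCc2ccccc2)c1
F6 | step 8 | dilithium (3E)-5-[4-(benzyloxy)phenyl]penta-1,3-diene-1,1-bis(olate) | [Li+].[Li+].[O-]C([O-])=C/C=C/Cc1ccc(OCc2ccccc2)cc1
F7 | step 8 | {[(3E)-5-[4-(benzyloxy)phenyl]penta-1,3-diene-1,1-diyl]bis(oxy)}bis(trimethylsilane) | C[Si](C)(C)OC(O[Si](C)(C)C)=C/C=C/Cc1ccc(OCc2ccccc2)cc1
F8 | step 8 | [4-(benzyloxy)phenyl]{3-[4-(benzyloxy)benzyl]-2-{2-[3-(benzyloxy)-5-methoxyphenyl]ethyl}-6,6-bis[(trimethylsilyl)oxy]cyclohexa-1,4-dien-1-yl}methanone | C[Si](C)(C)OC1(O[Si](C)(C)C)C=CC(Cc2ccc(OCc3ccccc3)cc2)C(CCc2cc(OC)cc(OCc3ccccc3)c2)=C1C(=O)c1ccc(OCc2ccccc2)cc1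
F9 | step 10 | [4-(benzyloxy)phenyl]{6-(benzyloxy)-3-[4-(benzyloxy)benzyl]-2-{2-[3-(benzyloxy)-5-methoxyphenyl]ethyl}phenyl}methanone | O=C(c1ccc(OCc2ccccc2)cc1)c1c(OCc2ccccc2)ccc(Cc2ccc(OCc3ccccc3)cc2)c1CCc1cc(OC)cc(OCc2ccccc2)c1
F10 | step 10 | [4-(benzyloxy)phenyl]{6-(benzyloxy)-3-[4-(benzyloxy)benzyl]-2-{2-[3-(benzyloxy)-5-methoxyphenyl]ethyl}phenyl}methanol (racemic) | OC(c1ccc(OCc2ccccc2)cc1)c1c(OCc2ccccc2)ccc(Cc2ccc(OCc3ccccc3)cc2)c1CCc1cc(OC)cc(OCc2ccccc2)c1
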